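**Retrosynthetic overview**

1. Target ⇐ triple Lindlar semi-hydrogenation of a skipped triyne ⇐ Cu(I) coupling of a ring-bound terminal alkyne with methyl 10-bromodeca-5,8-diynoate (itself from methyl hex-5-ynoate and 1,4-dibromobut-2-yne).
2. Ring-bound alkyne (epoxy chloride) ⇐ Appel inversion (C–Cl) ⇐ hydroxyl-directed epoxidation (C–O, oxirane) ⇐ CBS reduction of an ethyl ketone ⇐ trans-2-ethynylcyclopent-3-ene-1-carboxylic acid.
3. That acid ⇐ anti-SN2' alkynylcopper opening of the bridged allylic lactone 2-oxabicyclo[2.2.1]hept-5-en-3-one.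
4. Lactone ⇐ key C–O bond formation: catalytic enantioselective desymmetrising selenolactonisation / selenoxide elimination of achiral cyclopent-3-ene-1-carboxylic acid, which fixes the absolute configuration.
5. Ring order: the carbocycle is bought; the bridged γ-lactone ring is made first and opened again; the oxirane is the last ring formed.

Assumption: N-(phenylselanyl)phthalimide, the cinchona squaramide catalyst, (S)-Me-CBS, EtLi solution and Lindlar catalyst are bought; which pseudo-enantiomeric catalyst (quinidine- or quinine-derived) gives (1S,4R)-4 must be fixed by a first trial.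

**Route**

Step 1
Reactants: 1 cyclopent-3-ene-1-carboxylic acid; 2 N-(phenylselanyl)phthalimide
Product: 4 (1S,4R)-2-oxabicyclo[2.2.1]hept-5-en-3-one, via selenolactone 3 (not isolated)
Conditions: 2 (1.1 equiv), epi-quinidine- or epi-quinine-derived 3,5-(CF3)2-aryl squaramide (10 mol %, the pseudo-enantiomer that leads to (1S,4R)-4), CH2Cl2–toluene, −60 °C; then pyridine, 30% aq. H2O2, 0 °C → rt; 4 kept cold and used as a solution
Reagents that add atoms: none
Why: Proposed new method: a catalytic enantioselective desymmetrising selenolactonisation in which the squaramide N–H groups bind the selenenyl donor and the quinuclidinium ion-pairs with the carboxylate, so that the carboxylate (which can only open the seleniranium on the ring face anti to it) closes inside a chiral ion pair onto one of the two enantiotopic alkene carbons of the reversibly formed meso-seleniranium and thereby sets both lactone stereocentres in the C–O bond-forming step, after which the rigid exo-selenoxide syn-eliminates with the neighbouring exo-H (the bridgehead direction is barred by Bredt's rule) to give 4; the closest known chemistry is cinchona-catalysed enantiofacial selenolactonisation of alkenoic acids, H-bond-donor-catalysed selenoetherification through dynamic seleniranium ions, and the racemic Nicolaou phenylselenolactonisation–selenoxide elimination.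

Step 2
Reactants: 4 (1S,4R)-2-oxabicyclo[2.2.1]hept-5-en-3-one; 5 ethynyltrimethylsilane
Product: 7 (1R,2R)-2-ethynylcyclopent-3-ene-1-carboxylic acid, via TMS-alkynyl acid 6 (not isolated)
Conditions: 5 (2.2 equiv), EtMgBr (2.0 equiv), THF, 0 °C → rt; CuBr·SMe2 (2.0 equiv), −20 °C; 4, −20 → 0 °C; then MeOH, K2CO3, rt; 1 M HCl work-up
Reagents that add atoms: ethynyltrimethylsilane (5), C#C[Si](C)(C)C
Why: Copper-mediated anti-SN2' allylic substitution, in which the strain-activated bridged allylic lactone is attacked by the alkynylcopper at the γ-carbon (next to the carboxyl-bearing carbon) on the face opposite the departing carboxylate, setting the trans C1/C2 relationship by chirality transfer, followed by K2CO3/MeOH protodesilylation.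

Step 3
Reactants: 7 (1R,2R)-2-ethynylcyclopent-3-ene-1-carboxylic acid; 8 ethyllithium
Product: 10 1-[(1R,2R)-2-ethynylcyclopent-3-en-1-yl]propan-1-one, via lithium gem-diolate 9 (not isolated)
Conditions: 8 (3.3 equiv), Et2O–THF, −78 → 0 °C; inverse quench into 1 M HCl at 0 °C
Reagents that add atoms: ethyllithium (8), [Li]CC
Why: Ketone synthesis from a carboxylic acid and an organolithium, in which two equivalents deprotonate CO2H and C≡C–H and the third adds to the lithium carboxylate to give gem-diolate 9, which cannot add again and collapses to the ketone only on acidic quench, so no tertiary alcohol forms and the trans (more stable) α-centre is kept.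

Step 4
Reactants: 10 1-[(1R,2R)-2-ethynylcyclopent-3-en-1-yl]propan-1-one
Product: 11 (1R)-1-[(1R,2R)-2-ethynylcyclopent-3-en-1-yl]propan-1-ol
Conditions: (S)-Me-CBS (15 mol %), catecholborane (1.8 equiv), toluene, −78 °C; aq. NaOH work-up; chromatography
Reagents that add atoms: none
Why: Corey–Bakshi–Shibata reduction, in which the (S)-oxazaborolidine treats the branched ring carbon as the large and ethyl as the small group and delivers hydride under catalyst control to give the (1R)-carbinol, while catecholborane at −78 °C leaves alkene and alkyne untouched; the minor epimer, and material from any minor enantiomer of 10 (which becomes a diastereomer), is removed by chromatography.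

Step 5
Reactants: 11 (1R)-1-[(1R,2R)-2-ethynylcyclopent-3-en-1-yl]propan-1-ol; 12 tert-butyl hydroperoxide
Product: 13 (1R)-1-[(1R,2R,3R,5S)-2-ethynyl-6-oxabicyclo[3.1.0]hexan-3-yl]propan-1-ol
Conditions: VO(acac)2 (5 mol %), 12 (1.5 equiv, decane solution), CH2Cl2, 0 °C → rt
Reagents that add atoms: tert-butyl hydroperoxide (12), CC(C)(C)OO
Why: Hydroxyl-directed vanadium-catalysed epoxidation (Sharpless–Michaelson type), in which the vanadate ester of the bishomoallylic carbinol delivers the peroxide oxygen to the ring face that carries the side chain, which is also the face anti to the alkynyl group, so both oxirane centres are set cis to C3 and trans to C2, and the alkyne is inert.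

Step 6
Reactants: 13 (1R)-1-[(1R,2R,3R,5S)-2-ethynyl-6-oxabicyclo[3.1.0]hexan-3-yl]propan-1-ol; 14 carbon tetrachloride
Product: 15 (1R,2R,3R,5S)-3-[(1S)-1-chloropropyl]-2-ethynyl-6-oxabicyclo[3.1.0]hexane
Conditions: PPh3 (2 equiv), 14 (5 equiv), NaHCO3, CH2Cl2, 40 °C
Reagents that add atoms: carbon tetrachloride (14), ClC(Cl)(Cl)Cl
Why: Appel reaction, in which chloride displaces the alkoxyphosphonium by SN2 with inversion and turns the (1R)-carbinol into the (1S)-chloride, with NaHCO3 buffering traces of HCl so the epoxide survives as in the known Appel chlorination of epoxy alcohols.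

Step 7
Reactants: 16 methyl hex-5-ynoate; 17 1,4-dibromobut-2-yne
Product: 18 methyl 10-bromodeca-5,8-diynoate
Conditions: 17 (4 equiv), CuI (0.5 equiv), Cs2CO3 (1.1 equiv), DMF, 0 °C → rt; excess 17 recovered
Reagents that add atoms: 1,4-dibromobut-2-yne (17), BrCC#CCBr
Why: Cu(I)-mediated coupling of a terminal alkyne with a propargylic bromide (Jeffery-type skipped-diyne synthesis), where the fourfold excess of the cheap symmetrical dibromide holds the reaction at mono-substitution and the ester tolerates the carbonate base.

Step 8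
Reactants: 15 (1R,2R,3R,5S)-3-[(1S)-1-chloropropyl]-2-ethynyl-6-oxabicyclo[3.1.0]hexane; 18 methyl 10-bromodeca-5,8-diynoate
Product: 19 methyl 12-[(1R,2R,3R,5S)-3-[(1S)-1-chloropropyl]-6-oxabicyclo[3.1.0]hexan-2-yl]dodeca-5,8,11-triynoate
Conditions: 18 (1.2 equiv), CuI (1 equiv), Cs2CO3 (1.1 equiv), DMF, rt, dark; used promptly
Reagents that add atoms: methyl 10-bromodeca-5,8-diynoate (18), BrCC#CCC#CCCCC(=O)OC
Why: The same copper-acetylide propargylation, run under mild carbonate conditions that leave the epoxide, the secondary chloride and the ester untouched and involve no stereocentre.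

Step 9
Reactants: 19 methyl 12-[(1R,2R,3R,5S)-3-[(1S)-1-chloropropyl]-6-oxabicyclo[3.1.0]hexan-2-yl]dodeca-5,8,11-triynoate
Product: 20 methyl (5Z,8Z,11Z)-12-[(1R,2S,3R,5S)-3-[(1S)-1-chloropropyl]-6-oxabicyclo[3.1.0]hexan-2-yl]dodeca-5,8,11-trienoate
Conditions: H2 (1 atm), Lindlar catalyst, quinoline, hexane–EtOAc, 0 °C → rt, stopped at 3 equiv H2
Reagents that add atoms: none
Why: Lindlar semi-hydrogenation, in which syn delivery of hydrogen on the poisoned palladium surface turns each of the three alkynes into a Z-alkene and sets the 5Z,8Z,11Z geometry while epoxide, secondary chloride and ester are inert; the ring C2 descriptor changes from R to S only because the CIP priority of the side chain changes.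

**Compound list**

1 | cyclopent-3-ene-1-carboxylic acid | OC(=O)C1CC=CC1 | starting material
2 | N-(phenylselanyl)phthalimide | O=C1N([Se]c2ccccc2)C(=O)c2ccccc12 | starting material
3 | (1S,4R,6S)-6-(phenylselanyl)-2-oxabicyclo[2.2.1]heptan-3-one | O=C1[C@@H]2C[C@H](O1)[C@@H]([Se]c3ccccc3)C2 | intermediate
4 | (1S,4R)-2-oxabicyclo[2.2.1]hept-5-en-3-one | O=C1[C@@H]2C[C@H](O1)C=C2 | intermediate
5 | ethynyltrimethylsilane | C#C[Si](C)(C)C | starting material
6 | (1R,2R)-2-[(trimethylsilyl)ethynyl]cyclopent-3-ene-1-carboxylic acid (present as its metal carboxylate) | OC(=O)[C@@H]1CC=C[C@H]1C#C[Si](C)(C)C | intermediate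
7 | (1R,2R)-2-ethynylcyclopent-3-ene-1-carboxylic acid | OC(=O)[C@@H]1CC=C[C@H]1C#C | intermediate
8 | ethyllithium | [Li]CC | starting material
9 | trilithium salt of 1-[(1R,2R)-2-ethynylcyclopent-3-en-1-yl]propane-1,1-diol (O,O-dilithio gem-diolate and lithium acetylide) | [Li+].[Li+].[Li+].CCC([O-])([O-])[C@@H]1CC=C[C@H]1C#[C-] | intermediate
10 | 1-[(1R,2R)-2-ethynylcyclopent-3-en-1-yl]propan-1-one | CCC(=O)[C@@H]1CC=C[C@H]1C#C | intermediate
11 | (1R)-1-[(1R,2R)-2-ethynylcyclopent-3-en-1-yl]propan-1-ol | CC[C@@H](O)[C@@H]1CC=C[C@H]1C#C | intermediate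
12 | tert-butyl hydroperoxide | CC(C)(C)OO | starting material
13 | (1R)-1-[(1R,2R,3R,5S)-2-ethynyl-6-oxabicyclo[3.1.0]hexan-3-yl]propan-1-ol | CC[C@@H](O)[C@@H]1C[C@@H]2O[C@@H]2[C@H]1C#C | intermediate
14 | carbon tetrachloride | ClC(Cl)(Cl)Cl | starting material
15 | (1R,2R,3R,5S)-3-[(1S)-1-chloropropyl]-2-ethynyl-6-oxabicyclo[3.1.0]hexane | CC[C@H](Cl)[C@@H]1C[C@@H]2O[C@@H]2[C@H]1C#C | intermediate
16 | methyl hex-5-ynoate | C#CCCCC(=O)OC | starting material
17 | 1,4-dibromobut-2-yne | BrCC#CCBr | starting material
18 | methyl 10-bromodeca-5,8-diynoate | BrCC#CCC#CCCCC(=O)OC | intermediate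
19 | methyl 12-[(1R,2R,3R,5S)-3-[(1S)-1-chloropropyl]-6-oxabicyclo[3.1.0]hexan-2-yl]dodeca-5,8,11-triynoate | CC[C@H](Cl)[C@@H]1C[C@@H]2O[C@@H]2[C@H]1C#CCC#CCC#CCCCC(=O)OC | intermediate
20 | methyl (5Z,8Z,11Z)-12-[(1R,2S,3R,5S)-3-[(1S)-1-chloropropyl]-6-oxabicyclo[3.1.0]hexan-2-yl]dodeca-5,8,11-trienoate | CC[C@H](Cl)[C@@H]1C[C@@H]2O[C@@H]2[C@H]1/C=C\C/C=C\C/C=C\CCCC(=O)OC | target

**Step count and risks**

Total step count: 9. Longest linear sequence: 8 (steps 1–6, 8, 9); step 7 is a one-step side branch.

The three steps most likely to fail: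

Step 1 is the new desymmetrising selenolactonisation; the risk is low enantioselectivity or poor turnover with the bridged product. The fallback uses known chemistry and sets out from 1. Racemic Nicolaou phenylselenolactonisation (PhSeCl, Et3N, CH2Cl2, −78 °C) gives rac-6-(phenylselanyl)-2-oxabicyclo[2.2.1]heptan-3-one F1, and H2O2/pyridine gives rac-2-oxabicyclo[2.2.1]hept-5-en-3-one F2. The conditions of step 2 then convert F2 by way of rac-trans-2-[(trimethylsilyl)ethynyl]cyclopent-3-ene-1-carboxylic acid F3 into rac-trans-2-ethynylcyclopent-3-ene-1-carboxylic acid F4. F4 is resolved classically by crystallising 1-phenylethylammonium (1R,2R)-2-ethynylcyclopent-3-ene-1-carboxylate F5, while 1-phenylethylammonium (1S,2S)-2-ethynylcyclopent-3-ene-1-carboxylate F6 stays in the mother liquor (the amine is used as whichever enantiomer gives the less soluble salt with the (1R,2R)-acid). Acidification of F5 comes back to the route at 7.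

Step 2 is risky because alkynylcopper reagents transfer poorly and a lactone carboxylate has not been shown as the leaving group for this anti-SN2' alkynylation; direct SN2 or carbonyl attack could compete. The fallback sets out from 4. Methanolysis (K2CO3, MeOH, 0 °C) gives methyl (1R,4S)-4-hydroxycyclopent-2-ene-1-carboxylate F7, and esterification with picolinic acid (EDC, DMAP) gives (1S,4R)-4-(methoxycarbonyl)cyclopent-2-en-1-yl pyridine-2-carboxylate F8. The known chelation-assisted anti-SN2' alkynylation of cyclopentenyl picolinates (TMSC≡CMgBr, CuBr·SMe2, THF) then gives methyl (1R,2R)-2-[(trimethylsilyl)ethynyl]cyclopent-3-ene-1-carboxylate F9. LiOH in THF/MeOH/H2O cleaves the ester and the silyl group and comes back to the route at 7.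

Step 6 is risky because the carbinol is β-branched, so SN2 is slow; elimination, incomplete inversion or participation of the cis epoxide oxygen could intervene. The fallback sets out from 11 and runs the Appel reaction before the epoxide exists, giving (3R,4R)-4-[(1S)-1-chloropropyl]-3-ethynylcyclopent-1-ene F10. Epoxidation of F10 with mCPBA/NaHCO3 in CH2Cl2 then relies on steric control (attack anti to the allylic alkynyl group) instead of hydroxyl direction. Face selectivity is expected to be only moderate, so the diastereomers are separated by chromatography, and the sequence comes back to the route at 15.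

**Further compounds**

F1 | step 1 | rac-(1R*,4S*,6R*)-6-(phenylselanyl)-2-oxabicyclo[2.2.1]heptan-3-one | O=C1OC2CC1CC2[Se]c1ccccc1
F2 | step 1 | rac-2-oxabicyclo[2.2.1]hept-5-en-3-one | O=C1OC2CC1C=C2
F3 | step 1 | rac-(1R*,2R*)-2-[(trimethylsilyl)ethynyl]cyclopent-3-ene-1-carboxylic acid | OC(=O)C1CC=CC1C#C[Si](C)(C)C
F4 | step 1 | rac-(1R*,2R*)-2-ethynylcyclopent-3-ene-1-carboxylic acid | OC(=O)C1CC=CC1C#C
F5 | step 1 | 1-phenylethylammonium (1R,2R)-2-ethynylcyclopent-3-ene-1-carboxylate (the SMILES of F5 and F6 omit the configuration of the enantiopure amine) | [O-]C(=O)[C@@H]1CC=C[C@H]1C#C.CC([NH3+])c1ccccc1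
F6 | step 1 | 1-phenylethylammonium (1S,2S)-2-ethynylcyclopent-3-ene-1-carboxylate | [O-]C(=O)[C@H]1CC=C[C@@H]1C#C.CC([NH3+])c1ccccc1
F7 | step 2 | methyl (1R,4S)-4-hydroxycyclopent-2-ene-1-carboxylate | COC(=O)[C@@H]1C[C@H](O)C=C1
F8 | step 2 | (1S,4R)-4-(methoxycarbonyl)cyclopent-2-en-1-yl pyridine-2-carboxylate | COC(=O)[C@@H]1C[C@H](OC(=O)c2ccccn2)C=C1
F9 | step 2 | methyl (1R,2R)-2-[(trimethylsilyl)ethynyl]cyclopent-3-ene-1-carboxylate | COC(=O)[C@@H]1CC=C[C@H]1C#C[Si](C)(C)C
F10 | step 6 | (3R,4R)-4-[(1S)-1-chloropropyl]-3-ethynylcyclopent-1-ene | CC[C@H](Cl)[C@@H]1CC=C[C@H]1C#C
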